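You may take the rising peaks of X below as E converting better at a higher charge, and then you would go looking for a rate when a subtraction may do. These are closed, stirred flasks of the substrate E, with G beside it, giving the product X.

| flask | E | G | remark | time |
|---|---|---|---|---|
| teal | 0.031 M | 0.010 M | run made earlier |  |
| ochre | 0.079 M | 0.010 M | run made earlier |  |
| violet | 0.19 M | 0.010 M | run made earlier |  |
| birch | 0.030 M | 0.0100 M |  | 15 min |
| alder | 0.20 M | 0.0100 M |  | 15 min |
| ash | 0.050 M | 0.0100 M |  | 15 min |
| elm | 0.080 M | 0.0100 M |  | 15 min |

- teal (time / min: X / %): 0.833: 22.5; 2.00: 33.7; 5.00: 37.6; 10.0: 36.8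
- ochre (time / min: X / %): 2.50: 42.9; 5.00: 47.2; 8.00: 48.2; 10.0: 46.1
- violet (time / min: X / %): 1.33: 35.5; 4.00: 51.3; 6.00: 52.5; 10.0: 50.2

(readings scatter by 0.5 percentage points)

1. all flasks from highest to lowest amount of X, in percent of the E charged, at 15 min (birch / alder / ash / elm)
2. the amount of X, in percent of the E charged of the flask you put first, at 15 min
3. the amount of X, in percent of the E charged of the flask you put last, at 15 min

Read the peaks run by run: teal 37.6%, ochre 48.2%, violet 52.5%. Suppose each G removes one E for good, G being the limiting reagent of that loss. Birch would then keep 66.7% of its charge. This fraction, one minus c_G/c_E, I call the free share. For the runs it is 67.7%, 87.3% and 94.7%, and peak over free share reads 55.5%, 55.2% and 55.4%, level within the scatter of 0.5 percentage points.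

So the end state looks like a fixed part of the free share, on average 55.4%. The last readings, at 10.0 min, give 53.4%. The highest readings stood near 6.33 min on average, so a straight fade reaches 50.6% at 15 min. My reckoning multiplies that part by the free share: 33.8% for birch and, with a free share of 95.0%, 48.1% for alder, while ash, with 80.0%, and elm, with 87.5%, lie between them.

The forecast gives alder > elm > ash > birch, top 48% (45.5% to 50.5%) and low 34% (31.5% to 36.5%), on the ground that “a constant fraction of the rest becomes X”.

The flasks give alder > elm > ash > birch, top 48.8% and low 34.2%.

    E + G → L (k = 1.37 /M/s)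
    X ⇌ Q (K = 0.340, k = 0.00212 /s)
    E ⇌ X (K = 2.60, k = 0.00744 /s)
    X ⇌ D (K = 0.734, k = 2.83 × 10⁻⁴ /s)
    Q ⇌ E (k = 4.05 × 10⁻⁴ /s)

Divide the X at 15 min by the free share and birch gives 51.3%, alder 51.4%. With more G, birch would leave the forecast's range: at 0.0129 M of G its X has moved by 5 points, and the forecast's low allows 2.5 points. Now take birch's neighbour, charged with 0.0040 M of G and otherwise held. Its free share is 86.7%, and birch's part of the free share gives 44.5%. The neighbour holds 44.5% of X at 15.0 min.

The runs come from a simulation with made-up constants; noise was put on by code.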